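Substrate decay per unit of catalyst charged reads 0.00224 M⁻¹ s⁻¹ in the noon run and 0.00221 M⁻¹ s⁻¹ in the winter run, close together, and the reckoning for this flask rests on these two figures.

in all of them: substrate 0.18 M; gas 17 mM (held)

| flask | free catalyst | remark | time |
|---|---|---|---|
| noon | 14 mM | run made earlier |  |
| winter | 20 mM | run made earlier |  |
| flask | 27 mM |  | 15 h |

| run | time / h | target / % | substrate / % |
|---|---|---|---|
| noon | 1.33 | 12.0 | 87.7 |
| noon | 2.50 | 21.0 | 77.9 |
| noon | 4.00 | 34.4 | 65.6 |
| noon | 6.00 | 48.0 | 52.6 |
| noon | 10.0 | 67.2 | 32.3 |
| noon | 20.0 | 90.1 | 9.9 |
| winter | 1.33 | 14.8 | 82.7 |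
| winter | 2.50 | 29.7 | 68.9 |
| winter | 4.00 | 44.7 | 54.5 |
| winter | 6.00 | 59.9 | 39.1 |
| winter | 10.0 | 80.3 | 20.4 |
| winter | 20.0 | 96.6 | 2.5 |

(readings scatter by 0.5 percentage points)

- at the start none of partner is dissolved
- the analysis behind the earlier runs scatters by 0.5 percentage points, standard deviation
- steps thought possible: partner + free catalyst <-> catalyst intermediate A; substrate + catalyst intermediate A <-> catalyst intermediate B; catalyst intermediate B -> by-product + catalyst intermediate C; catalyst intermediate C -> free catalyst + target; gas <-> partner

1. amount of target at 15 h, in percent of the substrate charged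
2. concentration of partner in solution at 1.5 h, in percent of saturation
3. the change that raises the amount of target at 15 h, in percent of the substrate charged most ("none" if none brings more than 2 percentage points) (Monday's / Sunday's / Friday's / none)
4. amount of target at 15 h, in percent of the substrate charged, after Monday's

- Monday's: doubling the amount of free catalyst, all else as stated
- Sunday's: doubling the saturation concentration of gas, all else as stated
- Friday's: doubling the transfer coefficient of the gas, all else as stated

A substrate that loses a fixed share of itself each hour decays first order, and its constant is the logarithm of charged over left, divided by the time. The steps thought possible hand the free catalyst back at the end of each turn, so a pseudo-first-order constant proportional to the catalyst charged is worth testing. At 10.0 h the noon run gives 0.113 h⁻¹ and the winter run 0.159 h⁻¹. Their ratio is 1.41, against 1.43 for the catalyst. Dividing each by its catalyst gives the opening figures, and their mean, 0.00223 M⁻¹ s⁻¹, is the specific constant: the first-order constant of substrate decay per unit of free catalyst charged.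

The first-order constant drifts, though. In the noon run it reads 0.0987 h⁻¹ at 1.33 h and higher at 10.0 h, so a figure for substrate left in this flask, reckoned from the readings at 10.0 h, may stand somewhat high. Target and substrate add up to 99.5% in the noon run at 10.0 h, so target is taken as the remainder.

My own reckoning for this flask, at 27 mM over 15 h, leaves 3.90% of substrate, hence 96.1% of target. Doubled catalyst leaves 0.152%, a gain of 3.7 percentage points. Both runs held the gas at 17 mM, so the specific constant is silent on Sunday's, Friday's and the partner.

The forecast gives 96% (94.5% to 97.5%), partner at 76% of saturation (62% to 90%), Monday's as best, and 99.4% after it, a little below my 99.8%. It adds: “Doubling transfer adds under 1 point”.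

The flask gives 96.6% of target, with 3.34% of substrate left at 15 h. Partner stands at 88.9% of saturation at 1.5 h, above the forecast's figure. Monday's gains most: 3.3 points, reaching 99.9%, against 1.7 points for Sunday's and 0.12 points for Friday's.

    partner + free catalyst ⇌ catalyst intermediate A (K = 130 M⁻¹, k = 0.919 M⁻¹ s⁻¹)
    substrate + catalyst intermediate A ⇌ catalyst intermediate B (K = 94.8 M⁻¹, k = 0.00368 M⁻¹ s⁻¹)
    catalyst intermediate B → by-product + catalyst intermediate C (k = 0.00325 s⁻¹)
    catalyst intermediate C → free catalyst + target (k = 0.0338 s⁻¹)
    gas ⇌ partner, rate k5*(csat - [partner]) (kL = 0.00423 s⁻¹)

With 0.016 M of free catalyst in place of 27 mM, the time unchanged, the specific constant leaves 14.6% of substrate; that neighbouring flask holds 13.9% and gives 85.9% of target.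

The data are simulated for substances that don't exist; noise was put on by code.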